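**Plan**
- The guanine is cut across its imidazole ring (C8–N7 and C8–N9), which leads back to a ring A salicylaldehyde and 2,5,6-triaminopyrimidin-4(3H)-one.
- The core is cut at two bonds at once, N4–C5 of the piperazine and C5–CH2 to ring A. The enabling feature is that C5, the piperazine carbon carrying the ring A benzyl group, sits between ring nitrogen N4 and a CH2–aryl carbon, the pattern left when N–H and aryl add syn across an N-allyl alkene.
- The open precursor is a tyrosine-derived 1,2-diamine with N-allyl on the α-nitrogen, NHBoc on the primary carbon and the ring A bromide on the phenol oxygen. It is cut at the diaryl ether C–O bond and at the CH2–N bond.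
- Forward order: diaryl ether, then the N-allyl diamine chain, then piperazine and 14-membered cyclophane in one operation, then the imidazole ring of the guanine.
- The C2 (S)-centre comes from L-tyrosine. The C5 (S)-centre is set in the key step by syn-aminopalladation under control of the macrocyclic tether.

Key step: step 7

Assumption: the target is taken as the free base in the 7H-guanine tautomer of its SMILES, and 16 is used as its commercial sulfate salt. Piperazine numbering: N1 is the former tyrosine nitrogen, C2 carries the ring B benzyl group, C5 the ring A benzyl group.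

**Step 1**
Reactants: 1 N-Boc-L-tyrosine methyl ester; 2 5-bromo-2-methoxyphenylboronic acid
Product: 3 methyl (S)-2-(Boc-amino)-3-[4-(5-bromo-2-methoxyphenoxy)phenyl]propanoate
Conditions: Cu(OAc)2 (1 equiv), pyridine, 4 Å molecular sieves, CH2Cl2, air, rt
Reagents that add atoms: 5-bromo-2-methoxyphenylboronic acid (2), COc1ccc(Br)cc1B(O)O
Why: Chan–Lam coupling, in which divalent copper mediates oxidative C–O bond formation between phenol and arylboronic acid at room temperature under air, should leave the carbamate N–H, the ester, the aryl bromide and the α-stereocentre untouched.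

**Step 2**
Reactants: 3 methyl (S)-2-(Boc-amino)-3-[4-(5-bromo-2-methoxyphenoxy)phenyl]propanoate
Product: 4 (S)-2-(Boc-amino)-3-[4-(5-bromo-2-methoxyphenoxy)phenyl]propanoic acid
Conditions: LiOH, THF/H2O, 0 °C; then 1 M HCl to pH 3
Reagents that add atoms: water (delivered as hydroxide from LiOH), O
Why: Saponification of a methyl ester with LiOH at 0 °C is fast enough to avoid epimerisation of the carbamate-protected α-centre and spares the Boc group and the diaryl ether.

**Step 3**
Reactants: 4 (S)-2-(Boc-amino)-3-[4-(5-bromo-2-methoxyphenoxy)phenyl]propanoic acid; 5 allyl bromide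
Product: 6 (S)-2-[allyl(Boc)amino]-3-[4-(5-bromo-2-methoxyphenoxy)phenyl]propanoic acid
Conditions: NaH (3 equiv), allyl bromide, THF, 0 °C to rt; then 1 M HCl to pH 3
Reagents that add atoms: allyl bromide (5), C=CCBr
Why: N-Alkylation of the Boc-amino acid dianion, in which the carboxylate formed first shields the α-proton from enolisation so that the carbamate nitrogen is deprotonated and allylated by SN2 displacement with the (S)-centre retained.

**Step 4**
Reactants: 6 (S)-2-[allyl(Boc)amino]-3-[4-(5-bromo-2-methoxyphenoxy)phenyl]propanoic acid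
Product: 8 tert-butyl allyl[(S)-1-[4-(5-bromo-2-methoxyphenoxy)phenyl]-3-hydroxypropan-2-yl]carbamate, via isobutyl carbonic mixed anhydride 7 (not isolated)
Conditions: i-BuOCOCl, N-methylmorpholine, THF, −15 °C; then NaBH4, H2O, 0 °C
Reagents that add atoms: none
Why: Mixed carbonic anhydride activation followed by NaBH4 reduction should give the primary alcohol without touching the alkene, the aryl bromide or the carbamate and without epimerisation, which a hydroborating reductant could not guarantee.

**Step 5**
Reactants: 8 tert-butyl allyl[(S)-1-[4-(5-bromo-2-methoxyphenoxy)phenyl]-3-hydroxypropan-2-yl]carbamate; 9 N-Boc-2-nitrobenzenesulfonamide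
Product: 10 tert-butyl allyl[(S)-1-[4-(5-bromo-2-methoxyphenoxy)phenyl]-3-[N-Boc-N-(2-nitrophenylsulfonyl)amino]propan-2-yl]carbamate
Conditions: PPh3, diisopropyl azodicarboxylate, THF, 0 °C to rt
Reagents that add atoms: N-Boc-2-nitrobenzenesulfonamide (9), CC(C)(C)OC(=O)NS(=O)(=O)c1ccccc1[N+](=O)[O-]
Why: Mitsunobu reaction with an acidic sulfonyl carbamate (Fukuyama–Mitsunobu alkylation) replaces the primary hydroxyl by nitrogen through SN2 at the CH2 carbon, away from the stereocentre, and the fully substituted neighbouring nitrogen cannot close an aziridine.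

**Step 6**
Reactants: 10 tert-butyl allyl[(S)-1-[4-(5-bromo-2-methoxyphenoxy)phenyl]-3-[N-Boc-N-(2-nitrophenylsulfonyl)amino]propan-2-yl]carbamate
Product: 11 tert-butyl allyl[(S)-1-[4-(5-bromo-2-methoxyphenoxy)phenyl]-3-(Boc-amino)propan-2-yl]carbamate
Conditions: PhSH, K2CO3, DMF, rt
Reagents that add atoms: none
Why: Thiolate attack on the 2-nitrophenyl ring (Meisenheimer adduct, loss of SO2; Fukuyama deprotection) removes the sulfonyl group under mild base and leaves the carbamate N–H needed for the key step, with the unactivated aryl bromide and the alkene inert.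

**Step 7**
Reactants: 11 tert-butyl allyl[(S)-1-[4-(5-bromo-2-methoxyphenoxy)phenyl]-3-(Boc-amino)propan-2-yl]carbamate
Product: 12 (2S,5S)-N,N'-di-Boc-O-methylpiperazinomycin
Conditions: Pd2(dba)3 (5 mol %), P(2-furyl)3 (40 mol %), NaOtBu (1.5 equiv), toluene, 105 °C, 0.005 M, slow addition of 11
Reagents that add atoms: none
Why: Proposed new method: zerovalent palladium inserts into the ring A C–Br bond, NaOtBu removes the carbamate N–H and a 13-membered aryl palladium amido complex forms, after which syn-aminopalladation of the N-allyl alkene makes the N4–C5 bond and C(sp3)–C(aryl) reductive elimination makes the CH2–ring A bond. The closest known reaction type is the Pd2(dba)3/P(2-furyl)3-catalysed carboamination of N-allyl-1,2-diamines with external aryl bromides to cis-disubstituted piperazines, together with carbamate-based carboaminations that give pyrrolidines; new here are the carbamate nucleophile in a six-membered closure and the delivery of the aryl group from within the molecule. The piperazine closes 6-exo-trig in the aminopalladation, and the 14-membered meta,para-cyclophane closes by reductive elimination out of a 15-membered palladacycle, so both chain ends are already held on the metal when the C–C bond forms. The new C5 centre is set by the syn-addition under tether control: the aryl group on palladium is tied through the diaryl ether and ring B to the (S)-centre at C2, and only the alkene face leading to the cis-(2S,5S) piperazine lets the ten-atom bridge span C2 and C5. The step needs carboamination to outrun β-hydride elimination, direct N-arylation, Heck-type closure and oligomerisation; the slow C–N reductive elimination of a carbamate amido complex, the electron-poor phosphine that speeds C–C reductive elimination, and high dilution are relied on for this.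

**Step 8**
Reactants: 12 (2S,5S)-N,N'-di-Boc-O-methylpiperazinomycin
Product: 14 (2S,5S)-N,N'-di-Boc-piperazinomycin, via piperazinomycin dihydrobromide 13 (not isolated)
Conditions: BBr3 (6 equiv), CH2Cl2, −78 to 0 °C; MeOH quench, concentrate; then Boc2O (2.2 equiv), NaHCO3, THF/H2O, rt
Reagents that add atoms: di-tert-butyl dicarbonate, CC(C)(C)OC(=O)OC(=O)OC(C)(C)C
Why: BBr3 cleaves the aryl methyl ether (and both Boc groups) but not the diaryl ether, and the freed secondary amines are then re-acylated selectively by Boc2O under aqueous bicarbonate, where the hindered phenol stays free.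

**Step 9**
Reactants: 14 (2S,5S)-N,N'-di-Boc-piperazinomycin
Product: 15 N,N'-di-Boc-piperazinomycin ring A salicylaldehyde (formyl group ortho to the phenol OH, on the carbon not bearing the aryl ether)
Conditions: MgCl2, Et3N, paraformaldehyde, THF, reflux; aq. HCl work-up
Reagents that add atoms: paraformaldehyde (as formaldehyde), C=O
Why: Magnesium-mediated ortho-formylation (Casnati–Skattebøl reaction): the magnesium phenoxide delivers formaldehyde to the only free ortho position of ring A (the other ortho carbon carries the aryl ether, the para carbon the CH2), and the benzylic alkoxide is oxidised to the aldehyde by hydride transfer to a second formaldehyde.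

**Step 10**
Reactants: 15 N,N'-di-Boc-piperazinomycin ring A salicylaldehyde; 16 2,5,6-triaminopyrimidin-4(3H)-one
Product: 18 N,N'-di-Boc-guanipiperazine A, via Schiff base 17 (not isolated)
Conditions: 16·H2SO4, NaOAc, DMSO, 60 °C, N2; then air, 100 °C
Reagents that add atoms: 2,5,6-triaminopyrimidin-4(3H)-one (16), Nc1nc(N)c(N)c(=O)[nH]1
Why: Traube-type purine synthesis: the most nucleophilic 5-amino group of 16 condenses with the aldehyde, the 6-amino group adds to the imine carbon and the dihydropurine is dehydrogenated by oxygen, which builds the imidazole ring with C8 bonded to ring A.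

**Step 11**
Reactants: 18 N,N'-di-Boc-guanipiperazine A
Product: 19 guanipiperazine A
Conditions: CF3CO2H/CH2Cl2 (1:2), rt; then aq. NH3 to pH 9
Reagents that add atoms: none
Why: Acidolysis of the two tert-butyl carbamates (loss of isobutene and CO2) frees both piperazine nitrogens without affecting the diaryl ether, the phenol, the guanine or the two stereocentres, and neutralisation gives the free base.

**Compound list**
1 | N-Boc-L-tyrosine methyl ester | COC(=O)[C@H](Cc1ccc(O)cc1)NC(=O)OC(C)(C)C | starting material
2 | 5-bromo-2-methoxyphenylboronic acid | COc1ccc(Br)cc1B(O)O | starting material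
3 | methyl (S)-2-(Boc-amino)-3-[4-(5-bromo-2-methoxyphenoxy)phenyl]propanoate | COC(=O)[C@H](Cc1ccc(Oc2cc(Br)ccc2OC)cc1)NC(=O)OC(C)(C)C | intermediate
4 | (S)-2-(Boc-amino)-3-[4-(5-bromo-2-methoxyphenoxy)phenyl]propanoic acid | OC(=O)[C@H](Cc1ccc(Oc2cc(Br)ccc2OC)cc1)NC(=O)OC(C)(C)C | intermediate
5 | allyl bromide | C=CCBr | starting material
6 | (S)-2-[allyl(Boc)amino]-3-[4-(5-bromo-2-methoxyphenoxy)phenyl]propanoic acid | OC(=O)[C@H](Cc1ccc(Oc2cc(Br)ccc2OC)cc1)N(CC=C)C(=O)OC(C)(C)C | intermediate
7 | isobutyl carbonic mixed anhydride of 6 (not isolated) | CC(C)COC(=O)OC(=O)[C@H](Cc1ccc(Oc2cc(Br)ccc2OC)cc1)N(CC=C)C(=O)OC(C)(C)C | intermediate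
8 | tert-butyl allyl[(S)-1-[4-(5-bromo-2-methoxyphenoxy)phenyl]-3-hydroxypropan-2-yl]carbamate | OC[C@H](Cc1ccc(Oc2cc(Br)ccc2OC)cc1)N(CC=C)C(=O)OC(C)(C)C | intermediate
9 | N-Boc-2-nitrobenzenesulfonamide | CC(C)(C)OC(=O)NS(=O)(=O)c1ccccc1[N+](=O)[O-] | starting material
10 | tert-butyl allyl[(S)-1-[4-(5-bromo-2-methoxyphenoxy)phenyl]-3-[N-Boc-N-(2-nitrophenylsulfonyl)amino]propan-2-yl]carbamate | C=CCN(C(=O)OC(C)(C)C)[C@H](CN(C(=O)OC(C)(C)C)S(=O)(=O)c1ccccc1[N+](=O)[O-])Cc1ccc(Oc2cc(Br)ccc2OC)cc1 | intermediate
11 | tert-butyl allyl[(S)-1-[4-(5-bromo-2-methoxyphenoxy)phenyl]-3-(Boc-amino)propan-2-yl]carbamate (key-step precursor) | C=CCN(C(=O)OC(C)(C)C)[C@H](CNC(=O)OC(C)(C)C)Cc1ccc(Oc2cc(Br)ccc2OC)cc1 | intermediate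
12 | (2S,5S)-N,N'-di-Boc-O-methylpiperazinomycin (key-step product) | COc1ccc2cc1Oc1ccc(cc1)C[C@H]1CN(C(=O)OC(C)(C)C)[C@H](CN1C(=O)OC(C)(C)C)C2 | intermediate
13 | piperazinomycin dihydrobromide (not isolated) | Oc1ccc2cc1Oc1ccc(cc1)C[C@H]1CN[C@H](CN1)C2.Br.Br | intermediate
14 | (2S,5S)-N,N'-di-Boc-piperazinomycin | Oc1ccc2cc1Oc1ccc(cc1)C[C@H]1CN(C(=O)OC(C)(C)C)[C@H](CN1C(=O)OC(C)(C)C)C2 | intermediate
15 | N,N'-di-Boc-piperazinomycin ring A salicylaldehyde | O=Cc1cc2cc(c1O)Oc1ccc(cc1)C[C@H]1CN(C(=O)OC(C)(C)C)[C@H](CN1C(=O)OC(C)(C)C)C2 | intermediate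
16 | 2,5,6-triaminopyrimidin-4(3H)-one | Nc1nc(N)c(N)c(=O)[nH]1 | starting material
17 | Schiff base of 15 at the 5-amino group of 16 (not isolated) | Nc1nc(N)c(/N=C/c2cc3cc(c2O)Oc2ccc(cc2)C[C@H]2CN(C(=O)OC(C)(C)C)[C@H](CN2C(=O)OC(C)(C)C)C3)c(=O)[nH]1 | intermediate
18 | N,N'-di-Boc-guanipiperazine A | Nc1nc2nc(-c3cc4cc(c3O)Oc3ccc(cc3)C[C@H]3CN(C(=O)OC(C)(C)C)[C@H](CN3C(=O)OC(C)(C)C)C4)[nH]c2c(=O)[nH]1 | intermediate
19 | guanipiperazine A | Nc1nc2nc(-c3cc4cc(c3O)Oc3ccc(cc3)C[C@H]3CN[C@H](CN3)C4)[nH]c2c(=O)[nH]1 | target

Total step count: 11. Longest linear sequence: 11 steps (1 to 19).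

**Steps most likely to fail**

Step 7 (key step). The aryl palladium amido complex may fail to reach the alkene, so that β-hydride elimination, direct N-arylation, Heck-type closure or oligomerisation take over. The fallback gives up the double closure and instead closes the macrocycle at the diaryl ether oxygen by an intramolecular Ullmann coupling on a preformed cis-piperazine. It sets out from 1. Mono-iodination ortho to the phenol (N-iodosuccinimide, MeCN, 0 °C) should give methyl N-Boc-3-iodo-L-tyrosinate F1. O-Methylation (MeI, K2CO3, acetone) then gives methyl N-Boc-3-iodo-O-methyl-L-tyrosinate F2, and saponification (LiOH, THF/H2O, then HCl) gives N-Boc-3-iodo-O-methyl-L-tyrosine F3. Coupling of F3 with commercial L-tyrosine methyl ester hydrochloride (COC(=O)[C@@H](N)Cc1ccc(O)cc1.Cl; EDC·HCl, HOBt, N-methylmorpholine, DMF) gives the dipeptide Boc-L-Tyr(3-I,Me)-L-Tyr-OMe F4. Boc removal with HCO2H and heating in 2-butanol/toluene closes the cis-diketopiperazine cyclo[L-Tyr-L-(3-iodo-O-methyl)Tyr] F5. BH3·THF at reflux reduces both lactams to (2S,5S)-2-(4-hydroxybenzyl)-5-(3-iodo-4-methoxybenzyl)piperazine F6, which Boc2O/NaHCO3 converts into the N,N'-di-Boc piperazine F7. Ullmann etherification of F7 (CuI, N,N-dimethylglycine, Cs2CO3, dioxane, 90 °C, high dilution) joins the ring B phenol oxygen to the iodine-bearing ring A carbon and comes back to the route at 12.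

Step 10. Oxidative ring closure of the Schiff base may stall, or the electron-rich aminopyrimidine and phenol may be over-oxidised, and the poor solubility of 16 may hold back the condensation. The fallback raises the ring A carbon to the acid oxidation level so that the imidazole closes by dehydration without an oxidant. It sets out from 15. Pinnick oxidation (NaClO2, NaH2PO4, 2-methyl-2-butene, t-BuOH/H2O) should give the N,N'-di-Boc-piperazinomycin ring A salicylic acid F8. Carbodiimide coupling with 16 as the free base (EDC·HCl, HOBt, pyridine, DMF) acylates the most nucleophilic 5-amino group and gives the 5-aroylamino-2,6-diaminopyrimidin-4(3H)-one F9. Heating F9 in aqueous NaOH/EtOH, then neutralising with AcOH, closes the imidazole ring by cyclodehydration (classical Traube closure) and comes back to the route at 18.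

Step 1. Protodeboronation of the ortho-methoxy boronic acid and slow transfer of the hindered aryl group to copper may leave the phenol unarylated. The fallback replaces the copper/boron oxidative coupling by metal-free ligand coupling at trivalent iodine. Commercial 4-bromo-2-iodoanisole (COc1ccc(Br)cc1I) is oxidised with mCPBA and TsOH·H2O in MeCN and trapped with 1,3,5-trimethoxybenzene to give (5-bromo-2-methoxyphenyl)(2,4,6-trimethoxyphenyl)iodonium tosylate F10. The fallback sets out from 1, whose phenoxide (KOtBu, THF, rt) should take up the 5-bromo-2-methoxyphenyl group of F10, the trimethoxyphenyl group staying on iodine, and it comes back to the route at 3.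

**Further compounds**
F1 | step 7 | methyl N-Boc-3-iodo-L-tyrosinate | COC(=O)[C@H](Cc1ccc(O)c(I)c1)NC(=O)OC(C)(C)C
F2 | step 7 | methyl N-Boc-3-iodo-O-methyl-L-tyrosinate | COC(=O)[C@H](Cc1ccc(OC)c(I)c1)NC(=O)OC(C)(C)C
F3 | step 7 | N-Boc-3-iodo-O-methyl-L-tyrosine | OC(=O)[C@H](Cc1ccc(OC)c(I)c1)NC(=O)OC(C)(C)C
F4 | step 7 | Boc-L-Tyr(3-I,Me)-L-Tyr-OMe | COC(=O)[C@H](Cc1ccc(O)cc1)NC(=O)[C@H](Cc1ccc(OC)c(I)c1)NC(=O)OC(C)(C)C
F5 | step 7 | cyclo[L-Tyr-L-(3-iodo-O-methyl)Tyr] | O=C1N[C@@H](Cc2ccc(O)cc2)C(=O)N[C@H]1Cc1ccc(OC)c(I)c1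
F6 | step 7 | (2S,5S)-2-(4-hydroxybenzyl)-5-(3-iodo-4-methoxybenzyl)piperazine | C1N[C@@H](Cc2ccc(O)cc2)CN[C@H]1Cc1ccc(OC)c(I)c1
F7 | step 7 | (2S,5S)-N,N'-di-Boc-2-(4-hydroxybenzyl)-5-(3-iodo-4-methoxybenzyl)piperazine | C1N(C(=O)OC(C)(C)C)[C@@H](Cc2ccc(O)cc2)CN(C(=O)OC(C)(C)C)[C@H]1Cc1ccc(OC)c(I)c1
F8 | step 10 | N,N'-di-Boc-piperazinomycin ring A salicylic acid | OC(=O)c1cc2cc(c1O)Oc1ccc(cc1)C[C@H]1CN(C(=O)OC(C)(C)C)[C@H](CN1C(=O)OC(C)(C)C)C2
F9 | step 10 | 5-aroylamino-2,6-diaminopyrimidin-4(3H)-one from F8 and 16 | Nc1nc(N)c(NC(=O)c2cc3cc(c2O)Oc2ccc(cc2)C[C@H]2CN(C(=O)OC(C)(C)C)[C@H](CN2C(=O)OC(C)(C)C)C3)c(=O)[nH]1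
F10 | step 1 | (5-bromo-2-methoxyphenyl)(2,4,6-trimethoxyphenyl)iodonium tosylate | COc1ccc(Br)cc1[I+]c1c(OC)cc(OC)cc1OC.Cc1ccc(cc1)S(=O)(=O)[O-]
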